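**Retrosynthetic overview** (ring numbering: C1 is the carbonyl/phenol carbon between C2–N and C6–Cl; C4 lies para to C1)
1. Chinikomycin B ⇐ oxidation of the hydroquinone ⇐ acid-induced 1,2-shift of the whole trienyl chain from C4 to C5 of a p-quinol ⇐ oxidative dearomatisation of a 2-amido-6-chloro-4-trienylphenol.
2. That phenol ⇐ Heck coupling of an aryl bromide with a terminal trienamide that already carries the aminocyclopentenone.
3. Aryl bromide ⇐ 2-aminophenol + (2E,4E,6R)-acid, then OH-directed para-Br and ortho-Cl. The acid ⇐ copper-catalysed asymmetric allylic alkylation (sets C6), cross-metathesis, Wittig.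
4. Trienamide ⇐ Wittig of pentadienal with the ylide of the N-(cyclopentenonyl)chloroacetamide ⇐ new four-to-five ring expansion of a bis-silyloxycyclobutene on an N-acylformimidate.
5. Ring order: the benzene ring is bought. The cyclopentenone ring is made first, by ring expansion. The six-membered ring is dearomatised, rearranged and finished as the quinone last.

Assumption: (E)-1-bromohept-2-ene and stabilised (E)-penta-2,4-dienal are taken as catalogue chemicals, and the sense of induction in step 1 is fixed by the choice of ligand enantiomer.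

**Step 1**
Reactants: 1 (E)-1-bromohept-2-ene
Product: 2 (R)-3-methylhept-1-ene
Conditions: MeMgBr (1.2 equiv, Et2O), CuBr·SMe2 (1 mol %), 1-[(dimethylamino)(2-diphenylphosphinophenyl)methyl]-2-(diphenylphosphino)ferrocene (Taniaphos, C43H39FeNP2, 1.1 mol %, enantiomer giving R), CH2Cl2, −75 °C
Reagents that add atoms: methylmagnesium bromide, C[Mg]Br
Why: Copper-catalysed asymmetric allylic alkylation, in which the chiral diphosphine–methylcopper species (monovalent copper) attacks the γ-carbon anti to bromide (SN2′), so the C–Me bond forms on one alkene face and sets C6 of the target as R (branched product strongly favoured, about 92 % ee for this substrate class, and crystalline 14 offers a later chance to raise it).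

**Step 2**
Reactants: 2 (R)-3-methylhept-1-ene; 3 methacrolein
Product: 4 (2E,4R)-2,4-dimethyloct-2-enal
Conditions: 3 (5 equiv), second-generation Hoveyda–Grubbs catalyst RuCl2(H2IMes)(=CH-C6H4-2-O-i-Pr) (5 mol %), CH2Cl2, 40 °C
Reagents that add atoms: none
Why: Olefin cross-metathesis of a hindered terminal alkene with an electron-poor 1,1-disubstituted partner gives the cross product as the thermodynamic E enal and does not touch the allylic stereocentre.

**Step 3**
Reactants: 4 (2E,4R)-2,4-dimethyloct-2-enal; 5 methyl 2-bromopropanoate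
Product: 8 methyl (2E,4E,6R)-2,4,6-trimethyldeca-2,4-dienoate, via phosphonium bromide 6 (not isolated), via stabilised ylide 7 (not isolated)
Conditions: 5 + PPh3 (1.3 equiv each), toluene, 80 °C; 1 M aq NaOH, rt, aqueous layer drawn off; then 4, 90 °C
Reagents that add atoms: triphenylphosphine, c1ccc(cc1)P(c1ccccc1)c1ccccc1 (only in 6 and 7)
Why: Wittig olefination with an α-methyl ester-stabilised ylide gives the E trisubstituted alkene under neutral conditions, so no dienamine or enolate pathway can epimerise the γ-stereocentre of the enal.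

**Step 4**
Reactants: 8 methyl (2E,4E,6R)-2,4,6-trimethyldeca-2,4-dienoate
Product: 9 (2E,4E,6R)-2,4,6-trimethyldeca-2,4-dienoic acid
Conditions: LiOH·H2O (5 equiv), THF/MeOH/H2O, 50 °C; then 1 M HCl
Reagents that add atoms: lithium hydroxide, [Li+].[OH-] (acid OH oxygen)
Why: Plain ester saponification, because hydroxide is far too weak a base to remove the remote allylic C6–H, so geometry and configuration are kept.

**Step 5**
Reactants: 9 (2E,4E,6R)-2,4,6-trimethyldeca-2,4-dienoic acid; 10 2-aminophenol
Product: 12 (2E,4E,6R)-N-(2-hydroxyphenyl)-2,4,6-trimethyldeca-2,4-dienamide, via acid chloride 11 (not isolated)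
Conditions: (COCl)2 (1.2 equiv), DMF (cat.), CH2Cl2, 0 °C → rt, evaporate; then 10 (1.05 equiv), pyridine (2 equiv), CH2Cl2, 0 °C
Reagents that add atoms: oxalyl chloride, O=C(Cl)C(=O)Cl (chlorine of 11 only)
Why: Acid chloride formation followed by chemoselective N-acylation, since the amine is much more nucleophilic than the phenol and any O-acyl product moves to nitrogen.

**Step 6**
Reactants: 12 (2E,4E,6R)-N-(2-hydroxyphenyl)-2,4,6-trimethyldeca-2,4-dienamide
Product: 14 (2E,4E,6R)-N-(5-bromo-3-chloro-2-hydroxyphenyl)-2,4,6-trimethyldeca-2,4-dienamide, via para-bromophenol 13 (not isolated)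
Conditions: NBS (1.0 equiv), MeCN, −20 → 0 °C, dark; then NCS (1.05 equiv), TsOH·H2O (10 mol %), rt
Reagents that add atoms: N-bromosuccinimide, O=C1CCC(=O)N1Br; N-chlorosuccinimide, O=C1CCC(=O)N1Cl
Why: Electrophilic aromatic halogenation steered by the stronger OH donor puts bromine para first and chlorine on the only free ortho carbon second, while the electron-poor dienamide does not react with N-halosuccinimides in the dark.

**Step 7**
Reactants: 15 chloroacetyl chloride; 16 ethyl formimidate hydrochloride; 17 1,2-bis(trimethylsilyloxy)cyclobutene (bis-TMS-protected enediol of 2-hydroxycyclobutanone)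
Product: 20 2-chloro-N-(2-hydroxy-5-oxocyclopent-1-en-1-yl)acetamide, via N-acylformimidate 18 (not isolated), via cyclobutanone adduct 19 (not isolated)
Conditions: 16, Et3N (2.0 equiv), Et2O, −10 °C, then 15; cold filtration; filtrate + 17 (1.2 equiv), BF3·OEt2 (3 equiv), CH2Cl2, −78 °C → rt; H2O quench, EtOAc extraction
Reagents that add atoms: none
Why: Proposed new method: an aza variant of geminal acylation in which the N-acylformimidate serves as a one-carbon 1,1-dielectrophile. BF3 activates its C=N bond for a Mukaiyama–Mannich-type attack by the bis-silyl enediol ether to give N,O-acetal 19. BF3 then ionises the ethoxy group to an N-acyliminium ion that has no β-hydrogen and sits next to a strained α-siloxycyclobutanone, so the ring acyl carbon migrates to the cationic carbon (semipinacol 1,2-acyl shift, four- to five-membered ring, driven by strain release and C=O formation). Desilylation and enolisation then give the 2-acylamino-1,3-dione, and no stereocentre is formed. The closest known reaction types are the Lewis-acid geminal acylation of acetals and ketals with the same cyclobutene (Mukaiyama aldol, then pinacol-type ring expansion) and N-acyliminium additions of silyl enol ethers.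

**Step 8**
Reactants: 20 2-chloro-N-(2-hydroxy-5-oxocyclopent-1-en-1-yl)acetamide; 21 (E)-penta-2,4-dienal
Product: 24 (2E,4E)-N-(2-hydroxy-5-oxocyclopent-1-en-1-yl)hepta-2,4,6-trienamide, via phosphonium chloride 22 (not isolated), via amide ylide 23 (not isolated)
Conditions: PPh3 (1.05 equiv), THF, 65 °C; t-BuOK (2.0 equiv), 0 °C; then 21 (1.2 equiv), 0 °C → rt; 1 M HCl work-up
Reagents that add atoms: triphenylphosphine, c1ccc(cc1)P(c1ccccc1)c1ccccc1 (only in 22 and 23)
Why: Wittig olefination with an amide-stabilised ylide (the first equivalent of base only parks the acidic enol as its enolate) gives mainly the 2E alkene, and the minor 2Z isomer is removed by crystallisation or equilibrated with a trace of iodine.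

**Step 9**
Reactants: 14 (2E,4E,6R)-N-(5-bromo-3-chloro-2-hydroxyphenyl)-2,4,6-trimethyldeca-2,4-dienamide; 24 (2E,4E)-N-(2-hydroxy-5-oxocyclopent-1-en-1-yl)hepta-2,4,6-trienamide
Product: 25 (2E,4E,6R)-N-{3-chloro-2-hydroxy-5-[(1E,3E,5E)-7-[(2-hydroxy-5-oxocyclopent-1-en-1-yl)amino]-7-oxohepta-1,3,5-trien-1-yl]phenyl}-2,4,6-trimethyldeca-2,4-dienamide
Conditions: 24 (1.3 equiv), Pd2(dba)3 (2.5 mol %), [HP(t-Bu)3]BF4 (6 mol %), Cy2NMe (3.5 equiv), BHT (trace), DMF, 45 °C
Reagents that add atoms: none
Why: Mizoroki–Heck reaction, in which zerovalent palladium with bulky P(t-Bu)3 inserts into C–Br but not C–Cl at mild temperature, carbopalladation occurs at the unhindered terminal CH2 of the triene, and syn β-hydride elimination gives the fully conjugated E alkene.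

**Step 10**
Reactants: 25 the 4-trienylphenol from step 9
Product: 26 (2E,4E,6R)-N-{5-chloro-3-hydroxy-3-[(1E,3E,5E)-7-[(2-hydroxy-5-oxocyclopent-1-en-1-yl)amino]-7-oxohepta-1,3,5-trien-1-yl]-6-oxocyclohexa-1,4-dien-1-yl}-2,4,6-trimethyldeca-2,4-dienamide (p-quinol)
Conditions: PhI(OAc)2 (1.05 equiv), MeCN/H2O 4:1, 0 °C
Reagents that add atoms: water, O
Why: Oxidative dearomatisation of a para-substituted phenol with trivalent iodine, where the phenol is by far the most easily oxidised site, water takes the phenoxenium ion at the para carbon C4 (both ortho carbons are blocked and the chain positions are deactivated by the terminal amide), and the new carbinol centre forms as a 1:1 mixture that is erased in step 11.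

**Step 11**
Reactants: 26 the p-quinol from step 10
Product: 28 chinikomycin B, via chinikomycin A hydroquinone 27 (not isolated)
Conditions: TFA/CH2Cl2 1:4, 0 °C → rt; then DDQ (1.0 equiv), 0 °C
Reagents that add atoms: none
Why: Quinol (dienone–phenol) rearrangement, a cationic 1,2-shift in which protonation of the C1 carbonyl makes C3 and C5 electrophilic, the π-assisted trienyl group (the only carbon substituent on C4) migrates to C5, the β-carbon of the α-chloroenone half, rather than to C3, the electron-rich β-carbon of the enamide half, the cation left at C4 is an oxocarbenium ion para to nitrogen, loss of H-5 aromatises irreversibly to 27, and DDQ then oxidises the hydroquinone to the quinone, with the carbinol centre vanishing and C6 of the side chain untouched.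

**Compound list**
1 | (E)-1-bromohept-2-ene | CCCC/C=C/CBr | starting material
2 | (R)-3-methylhept-1-ene | CCCC[C@@H](C)C=C | intermediate
3 | methacrolein | C=C(C)C=O | starting material
4 | (2E,4R)-2,4-dimethyloct-2-enal | CCCC[C@@H](C)/C=C(\C)C=O | intermediate
5 | methyl 2-bromopropanoate (racemic) | CC(Br)C(=O)OC | starting material
6 | (1-methoxy-1-oxopropan-2-yl)triphenylphosphonium bromide | CC(C(=O)OC)[P+](c1ccccc1)(c1ccccc1)c1ccccc1.[Br-] | intermediate
7 | methyl 2-(triphenylphosphoranylidene)propanoate | CC(C(=O)OC)=P(c1ccccc1)(c1ccccc1)c1ccccc1 | intermediate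
8 | methyl (2E,4E,6R)-2,4,6-trimethyldeca-2,4-dienoate | CCCC[C@@H](C)/C=C(C)/C=C(\C)C(=O)OC | intermediate
9 | (2E,4E,6R)-2,4,6-trimethyldeca-2,4-dienoic acid | CCCC[C@@H](C)/C=C(C)/C=C(\C)C(=O)O | intermediate
10 | 2-aminophenol | Nc1ccccc1O | starting material
11 | (2E,4E,6R)-2,4,6-trimethyldeca-2,4-dienoyl chloride | CCCC[C@@H](C)/C=C(C)/C=C(\C)C(=O)Cl | intermediate
12 | (2E,4E,6R)-N-(2-hydroxyphenyl)-2,4,6-trimethyldeca-2,4-dienamide | CCCC[C@@H](C)/C=C(C)/C=C(\C)C(=O)Nc1ccccc1O | intermediate
13 | (2E,4E,6R)-N-(5-bromo-2-hydroxyphenyl)-2,4,6-trimethyldeca-2,4-dienamide | CCCC[C@@H](C)/C=C(C)/C=C(\C)C(=O)Nc1cc(Br)ccc1O | intermediate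
14 | (2E,4E,6R)-N-(5-bromo-3-chloro-2-hydroxyphenyl)-2,4,6-trimethyldeca-2,4-dienamide | CCCC[C@@H](C)/C=C(C)/C=C(\C)C(=O)Nc1cc(Br)cc(Cl)c1O | intermediate
15 | chloroacetyl chloride | ClCC(=O)Cl | starting material
16 | ethyl formimidate hydrochloride | CCOC=N.Cl | starting material
17 | 1,2-bis(trimethylsilyloxy)cyclobutene (bis-TMS-protected enediol of 2-hydroxycyclobutanone, C4O2 core) | C[Si](C)(C)OC1=C(O[Si](C)(C)C)CC1 | starting material
18 | ethyl N-(chloroacetyl)formimidate | CCOC=NC(=O)CCl | intermediate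
19 | 2-chloro-N-{ethoxy[2-oxo-1-(trimethylsilyloxy)cyclobutyl]methyl}acetamide | CCOC(NC(=O)CCl)C1(O[Si](C)(C)C)CCC1=O | intermediate
20 | 2-chloro-N-(2-hydroxy-5-oxocyclopent-1-en-1-yl)acetamide | O=C(CCl)NC1=C(O)CCC1=O | intermediate
21 | (E)-penta-2,4-dienal | C=C/C=C/C=O | starting material
22 | {2-[(2-hydroxy-5-oxocyclopent-1-en-1-yl)amino]-2-oxoethyl}triphenylphosphonium chloride | O=C(C[P+](c1ccccc1)(c1ccccc1)c1ccccc1)NC1=C(O)CCC1=O.[Cl-] | intermediate
23 | N-(2-hydroxy-5-oxocyclopent-1-en-1-yl)-2-(triphenylphosphoranylidene)acetamide (present as its potassium enolate) | O=C(C=P(c1ccccc1)(c1ccccc1)c1ccccc1)NC1=C(O)CCC1=O | intermediate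
24 | (2E,4E)-N-(2-hydroxy-5-oxocyclopent-1-en-1-yl)hepta-2,4,6-trienamide | C=C/C=C/C=C/C(=O)NC1=C(O)CCC1=O | intermediate
25 | (2E,4E,6R)-N-{3-chloro-2-hydroxy-5-[(1E,3E,5E)-7-[(2-hydroxy-5-oxocyclopent-1-en-1-yl)amino]-7-oxohepta-1,3,5-trien-1-yl]phenyl}-2,4,6-trimethyldeca-2,4-dienamide | CCCC[C@@H](C)/C=C(C)/C=C(\C)C(=O)Nc1cc(/C=C/C=C/C=C/C(=O)NC2=C(O)CCC2=O)cc(Cl)c1O | intermediate
26 | p-quinol: (2E,4E,6R)-N-{5-chloro-3-hydroxy-3-[(1E,3E,5E)-7-[(2-hydroxy-5-oxocyclopent-1-en-1-yl)amino]-7-oxohepta-1,3,5-trien-1-yl]-6-oxocyclohexa-1,4-dien-1-yl}-2,4,6-trimethyldeca-2,4-dienamide, both carbinol epimers | CCCC[C@@H](C)/C=C(C)/C=C(\C)C(=O)NC1=CC(O)(/C=C/C=C/C=C/C(=O)NC2=C(O)CCC2=O)C=C(Cl)C1=O | intermediate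
27 | chinikomycin A: (2E,4E,6R)-N-{3-chloro-2,5-dihydroxy-4-[(1E,3E,5E)-7-[(2-hydroxy-5-oxocyclopent-1-en-1-yl)amino]-7-oxohepta-1,3,5-trien-1-yl]phenyl}-2,4,6-trimethyldeca-2,4-dienamide | CCCC[C@@H](C)/C=C(C)/C=C(\C)C(=O)Nc1cc(O)c(/C=C/C=C/C=C/C(=O)NC2=C(O)CCC2=O)c(Cl)c1O | intermediate
28 | chinikomycin B: (2E,4E,6R)-N-{5-chloro-4-[(1E,3E,5E)-7-[(2-hydroxy-5-oxocyclopent-1-en-1-yl)amino]-7-oxohepta-1,3,5-trien-1-yl]-3,6-dioxocyclohexa-1,4-dien-1-yl}-2,4,6-trimethyldeca-2,4-dienamide | CCCC[C@@H](C)/C=C(C)/C=C(\C)C(=O)NC1=CC(=O)C(/C=C/C=C/C=C/C(=O)NC2=C(O)CCC2=O)=C(Cl)C1=O | target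

**Totals.** Total step count: 11. Longest linear sequence: 9 (steps 1, 2, 3, 4, 5, 6, 9, 10, 11).

**Steps most likely to fail**

Step 7 (the new ring expansion; the risks are double addition of 17, alkyl instead of acyl migration, or loss of 18 before it reacts). The fallback uses known chemistry, sets out from 15 and comes back at 20. Cyclopentane-1,3-dione F1 is nitrated at C2 with fuming nitric acid to 2-nitrocyclopentane-1,3-dione F2. This is hydrogenated over Pd/C in methanolic HCl to 2-amino-3-hydroxycyclopent-2-en-1-one hydrochloride F3. F3 is N-acylated with 15 (Et3N, CH2Cl2/DMF, 0 °C) to give 20. The ring is then bought rather than built, at a cost of two more steps.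

Step 10 (water may attack the chain instead of C4, or the oxidant may touch the aminocyclopentenone). The fallback sets out from 12 and 23 and comes back at 26. It makes the carbinol by carbonyl addition, so no oxidant ever meets the triene.
- Compound 12 is dichlorinated (NCS, 2.1 equiv) to the 3,5-dichloro-2-hydroxyanilide F4.
- PhI(OAc)2 in aqueous MeCN expels the para chlorine of F4 and gives chloroquinone F5.
- (E)-2-(Tributylstannyl)vinyllithium (from (E)-1,2-bis(tributylstannyl)ethene and n-BuLi, 2.2 equiv, THF, −78 °C) adds to the unflanked C4 carbonyl to give stannylvinyl quinol F6.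
- In parallel, ylide 23 and (E)-3-bromoprop-2-enal F7 give bromodienamide F8.
- Stille coupling of F6 with F8 (PdCl2(MeCN)2, DMF, rt) gives 26.

Step 11 (migration to C3, or ionisation of the carbinol in place of the shift). The fallback sets out from 12 (by way of F4 and F5 above) and 24, and comes back at 27. It forms the C5–chain bond by cross-coupling instead of by migration. One equivalent of HBr (AcOH/CH2Cl2, 0 °C) adds to C5 of F5, the β-carbon of the chloroenone, to give bromochlorohydroquinone F9. Heck coupling of F9 with 24 under the conditions of step 9 gives 27, which is oxidised with DDQ as in step 11.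

**Further compounds**
F1 | step 7 | cyclopentane-1,3-dione | O=C1CCC(=O)C1
F2 | step 7 | 2-nitrocyclopentane-1,3-dione | O=C1CCC(=O)C1[N+](=O)[O-]
F3 | step 7 | 2-amino-3-hydroxycyclopent-2-en-1-one hydrochloride | NC1=C(O)CCC1=O.Cl
F4 | step 10 | (2E,4E,6R)-N-(3,5-dichloro-2-hydroxyphenyl)-2,4,6-trimethyldeca-2,4-dienamide | CCCC[C@@H](C)/C=C(C)/C=C(\C)C(=O)Nc1cc(Cl)cc(Cl)c1O
F5 | step 10 | (2E,4E,6R)-N-(5-chloro-3,6-dioxocyclohexa-1,4-dien-1-yl)-2,4,6-trimethyldeca-2,4-dienamide | CCCC[C@@H](C)/C=C(C)/C=C(\C)C(=O)NC1=CC(=O)C=C(Cl)C1=O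
F6 | step 10 | (2E,4E,6R)-N-{5-chloro-3-hydroxy-6-oxo-3-[(E)-2-(tributylstannyl)ethenyl]cyclohexa-1,4-dien-1-yl}-2,4,6-trimethyldeca-2,4-dienamide | CCCC[C@@H](C)/C=C(C)/C=C(\C)C(=O)NC1=CC(O)(/C=C/[Sn](CCCC)(CCCC)CCCC)C=C(Cl)C1=O
F7 | step 10 | (E)-3-bromoprop-2-enal | O=C/C=C/Br
F8 | step 10 | (2E,4E)-5-bromo-N-(2-hydroxy-5-oxocyclopent-1-en-1-yl)penta-2,4-dienamide | Br/C=C/C=C/C(=O)NC1=C(O)CCC1=O
F9 | step 11 | (2E,4E,6R)-N-(4-bromo-3-chloro-2,5-dihydroxyphenyl)-2,4,6-trimethyldeca-2,4-dienamide | CCCC[C@@H](C)/C=C(C)/C=C(\C)C(=O)Nc1cc(O)c(Br)c(Cl)c1O
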